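## Retrosynthetic overview

1. Ring A is phloroglucinol 1; the isopentyl chain plus C3/C4 is 5-methylhexanoyl chloride 2; the aryl–C4 bond is cut by a Friedel–Crafts disconnection back to ketone 3.
2. Ring B plus C2 is 3,4,5-trimethoxybenzoyl chloride 4; the C2–C3 bond is cut back to polyanion 5 of the ketone, whose C-aroylation gives diketone 6.
3. The O1–C2 bond of ring C is cut back to diketone 6; acid cyclodehydration gives flavone 7.
4. The three ring-B hydroxyls are carried as methyl ethers, so target 8 comes from 7 by O-demethylation.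
5. Ring order: rings A and B are bought intact; ring C (the pyranone) is the only ring formed, in step 2.

Assumption: the target has no stereocentre and no stereogenic double bond, so the compound drawn is made without stereocontrol; 1, 2 and 4 are taken as catalogue chemicals.

## Route

Step 1
Reactants: 1 phloroglucinol (benzene-1,3,5-triol, anhydrous); 2 5-methylhexanoyl chloride
Product: 3 5-methyl-1-(2,4,6-trihydroxyphenyl)hexan-1-one
Conditions: AlCl3 (4 equiv), CH2Cl2/MeNO2, 0 °C to 40 °C; then ice, 1 M HCl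
Reagents that add atoms: 5-methylhexanoyl chloride (compound 2), CC(C)CCCC(=O)Cl
Why: Friedel–Crafts C-acylation of the very electron-rich triol, where the first acyl group (chelated to aluminium and electron-withdrawing) suppresses a second acylation; no stereocentre is formed.

Step 2
Reactants: 3 5-methyl-1-(2,4,6-trihydroxyphenyl)hexan-1-one; 4 3,4,5-trimethoxybenzoyl chloride
Product: 7 5,7-dihydroxy-3-(3-methylbutyl)-2-(3,4,5-trimethoxyphenyl)-4H-chromen-4-one, via tetralithium polyanion 5 (not isolated), via beta-diketone 6 (not isolated)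
Conditions: LiN(SiMe3)2 (5 equiv), THF, −78 to −10 °C; 4 (1.0 equiv), −78 °C to rt; aq. HCl; crude into AcOH, H2SO4 (0.5%), 95–100 °C
Reagents that add atoms: 3,4,5-trimethoxybenzoyl chloride (compound 4), COc1cc(C(=O)Cl)cc(OC)c1OC
Why: Claisen-type C-aroylation of the lithium enolate within the polyanion (the aggregated lithium phenoxides are poor nucleophiles at low temperature) gives the Baker–Venkataraman-type diketone directly, and acid-catalysed cyclodehydration (hemiketal formation, then loss of water) closes ring C; the racemic, labile stereocentre of 6 is erased when C3 becomes sp2.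

Step 3
Reactants: 7 5,7-dihydroxy-3-(3-methylbutyl)-2-(3,4,5-trimethoxyphenyl)-4H-chromen-4-one
Product: 8 asplenetin, 5,7-dihydroxy-3-(3-methylbutyl)-2-(3,4,5-trihydroxyphenyl)-4H-chromen-4-one
Conditions: BBr3 (8 equiv), CH2Cl2, −78 °C to rt, Ar; then H2O, 0 °C
Reagents that add atoms: none
Why: Lewis-acid aryl methyl ether cleavage (BBr3 O-demethylation), in which boron binds each methoxy oxygen and bromide removes the methyl group by SN2, while the chromone, the alkyl chain and the free phenols are inert; no stereocentre is involved.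

## Compound list

1 | phloroglucinol (benzene-1,3,5-triol) | Oc1cc(O)cc(O)c1 | starting material
2 | 5-methylhexanoyl chloride | CC(C)CCCC(=O)Cl | starting material
3 | 5-methyl-1-(2,4,6-trihydroxyphenyl)hexan-1-one | CC(C)CCCC(=O)c1c(O)cc(O)cc1O | intermediate
4 | 3,4,5-trimethoxybenzoyl chloride | COc1cc(C(=O)Cl)cc(OC)c1OC | starting material
5 | tetralithium polyanion of ketone 3 ((Z)-enolate, three phenoxides) | CC(C)CC/C=C(\[O-])c1c([O-])cc([O-])cc1[O-].[Li+].[Li+].[Li+].[Li+] | intermediate
6 | 2-(3-methylbutyl)-1-(2,4,6-trihydroxyphenyl)-3-(3,4,5-trimethoxyphenyl)propane-1,3-dione (racemic at C2, configurationally labile) | CC(C)CCC(C(=O)c1cc(OC)c(OC)c(OC)c1)C(=O)c1c(O)cc(O)cc1O | intermediate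
7 | 5,7-dihydroxy-3-(3-methylbutyl)-2-(3,4,5-trimethoxyphenyl)-4H-chromen-4-one | CC(C)CCc1c(-c2cc(OC)c(OC)c(OC)c2)oc2cc(O)cc(O)c2c1=O | intermediate
8 | asplenetin, 5,7-dihydroxy-3-(3-methylbutyl)-2-(3,4,5-trihydroxyphenyl)-4H-chromen-4-one (achiral) | CC(C)CCc1c(-c2cc(O)c(O)c(O)c2)oc2cc(O)cc(O)c2c1=O | target

## Summary

Total step count: 3. Longest linear sequence: 3 steps (1 → 3 → 7 → 8).

Steps most likely to fail, with fallbacks:

Step 2 (highest risk). The alpha-branched enolate is more hindered than the acetophenone enolates this method is known for, so O-aroylation of a phenoxide may compete with C-aroylation. The fallback sets out from compound 3 and comes back at compound 7. Ketone 3 is esterified on all three hydroxyls with 4 (3.3 equiv, pyridine, cat. DMAP, rt) to give 2-(5-methylhexanoyl)benzene-1,3,5-triyl tris(3,4,5-trimethoxybenzoate) F3. Powdered KOH in pyridine at 50 °C then moves one ortho aroyl group from oxygen to the alpha-carbon (Baker–Venkataraman rearrangement) to give the bis-ester diketone F4. AcOH/H2SO4 at 100 °C closes ring C to the 5,7-bis(3,4,5-trimethoxybenzoyloxy)flavone F5. LiOH in THF/H2O followed by HCl removes the two remaining aryl esters and delivers 7.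

Step 3. Six B–O events are needed on one molecule, and the pyrogallol product oxidises easily in air, so demethylation may stall or the product may degrade on work-up. The fallback sets out from compound 3 and comes back at compound 8; it swaps methyl for benzyl so the last step is a neutral hydrogenolysis. Polyanion 5 (from 3 and LiN(SiMe3)2 as in step 2) is acylated with 3,4,5-tris(benzyloxy)benzoyl chloride F6 to give the benzyl-series diketone F7. TsOH·H2O (cat.) in toluene at 80 °C cyclodehydrates it to 5,7-dihydroxy-3-(3-methylbutyl)-2-[3,4,5-tris(benzyloxy)phenyl]-4H-chromen-4-one F8. H2 (1 atm) over 10% Pd/C in EtOAc/MeOH at rt removes the three benzyl groups and gives 8; the tetrasubstituted C2=C3 bond of the chromone is not reduced under these conditions.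

Step 1. AlCl3 acylation of a free triol can give O-acylation, di-C-acylation or tar. The fallback sets out from compound 1 and comes back at compound 3; it uses a nitrile as the electrophile (Houben–Hoesch reaction). Compound 1 and 5-methylhexanenitrile F1 in dry Et2O with a little fused ZnCl2 are saturated with HCl gas at 0 °C. The ketiminium chloride F2 that separates is then boiled in water and hydrolyses to ketone 3; this reaction stops cleanly at mono-C-acylation.

## Further compounds

F1 | step 1 | 5-methylhexanenitrile | CC(C)CCCC#N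
F2 | step 1 | 5-methyl-1-(2,4,6-trihydroxyphenyl)hexan-1-iminium chloride | CC(C)CCCC(=[NH2+])c1c(O)cc(O)cc1O.[Cl-]
F3 | step 2 | 2-(5-methylhexanoyl)benzene-1,3,5-triyl tris(3,4,5-trimethoxybenzoate) | CC(C)CCCC(=O)c1c(OC(=O)c2cc(OC)c(OC)c(OC)c2)cc(OC(=O)c2cc(OC)c(OC)c(OC)c2)cc1OC(=O)c1cc(OC)c(OC)c(OC)c1
F4 | step 2 | 5-hydroxy-4-[2-(3-methylbutyl)-3-oxo-3-(3,4,5-trimethoxyphenyl)propanoyl]-1,3-phenylene bis(3,4,5-trimethoxybenzoate) (racemic) | CC(C)CCC(C(=O)c1cc(OC)c(OC)c(OC)c1)C(=O)c1c(O)cc(OC(=O)c2cc(OC)c(OC)c(OC)c2)cc1OC(=O)c1cc(OC)c(OC)c(OC)c1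
F5 | step 2 | 3-(3-methylbutyl)-4-oxo-2-(3,4,5-trimethoxyphenyl)-4H-chromene-5,7-diyl bis(3,4,5-trimethoxybenzoate) | CC(C)CCc1c(-c2cc(OC)c(OC)c(OC)c2)oc2cc(OC(=O)c3cc(OC)c(OC)c(OC)c3)cc(OC(=O)c3cc(OC)c(OC)c(OC)c3)c2c1=O
F6 | step 3 | 3,4,5-tris(benzyloxy)benzoyl chloride | O=C(Cl)c1cc(OCc2ccccc2)c(OCc2ccccc2)c(OCc2ccccc2)c1
F7 | step 3 | 2-(3-methylbutyl)-1-(2,4,6-trihydroxyphenyl)-3-[3,4,5-tris(benzyloxy)phenyl]propane-1,3-dione (racemic) | CC(C)CCC(C(=O)c1cc(OCc2ccccc2)c(OCc2ccccc2)c(OCc2ccccc2)c1)C(=O)c1c(O)cc(O)cc1O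
F8 | step 3 | 5,7-dihydroxy-3-(3-methylbutyl)-2-[3,4,5-tris(benzyloxy)phenyl]-4H-chromen-4-one | CC(C)CCc1c(-c2cc(OCc3ccccc3)c(OCc3ccccc3)c(OCc3ccccc3)c2)oc2cc(O)cc(O)c2c1=O
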